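The whole route depends on cutting only the C2–O1 bond of the dioxane. C2 bears the catechol ring and is para-hydroxybenzylic, so oxidation makes it the terminus of a para-quinone methide. C3 bears the resorcinol ring, whose oxygens are meta. Its bond to O4 (para to the styryl arm on ring A) therefore stays intact and holds the stereochemical information. In one operation the key step turns a C2–H into the C2–O1 bond, closes the dioxane and sets C2 trans to C3. Its precursor is an acyclic (S)-1,2-diarylethyl ether of 3,4-dihydroxybenzaldehyde through O4. It has a free O1–H, a free 4-hydroxyl on the catechol ring and MOM ethers elsewhere.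

Key step: step 10

**Numbering used below**
- The dioxane is numbered O1–C2–C3–O4.
- Ring A is the benzo ring; the arm sits on C7, para to the carbon bearing O4.
- Ring B is the catechol ring on C2, ring C the resorcinol ring on C3, and ring D the resorcinol ring of the styryl arm.

**Design remarks**
- Aryl methyl ethers are avoided. BBr3 or related Lewis acids would attack both benzylic C–O bonds of the finished dioxane.
- Phenols that stay masked to the end are MOM ethers. The two phenols needed in the key step are THP ethers, which fall in aqueous acetic acid while MOM survives.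
- The arm is carried as a nitrile through the ether-forming step. A formyl group could accept hydride from the benzylic alkoxide and erode the C3 configuration.
- The phenol released by the key step is capped before the strongly basic olefination.

**Assumption:** each THP acetal carbon forms as a mixture of epimers and is left undefined in the SMILES; all epimers converge in step 9.

## Route

Step 1
Reactants: 1 catechol
Product: 2 2-(methoxymethoxy)phenol
Conditions: MOMCl (0.5 equiv relative to 1), iPr2NEt, CH2Cl2, 0 °C → rt
Reagents that add atoms: chloromethyl methyl ether (MOMCl), COCCl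
Why: Base-mediated O-alkylation (acetal-type Williamson etherification) stops at the mono-ether because the diol is in excess, and unreacted catechol is removed by aqueous extraction.

Step 2
Reactants: 2 2-(methoxymethoxy)phenol
Product: 3 4-bromo-2-(methoxymethoxy)phenol
Conditions: NBS (1.0 equiv), MeCN, 0 °C
Reagents that add atoms: N-bromosuccinimide, O=C1CCC(=O)N1Br
Why: Electrophilic aromatic bromination goes para to the free hydroxyl, the stronger donor, as in the bromination of guaiacol, and NBS releases no strong acid that could harm the MOM acetal.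

Step 3
Reactants: 3 4-bromo-2-(methoxymethoxy)phenol
Product: 4 2-[4-bromo-2-(methoxymethoxy)phenoxy]oxane
Conditions: 3,4-dihydro-2H-pyran, PPTS (cat.), CH2Cl2, rt
Reagents that add atoms: 3,4-dihydro-2H-pyran, C1=COCCC1
Why: Acid-catalysed addition of the phenol to the enol ether (tetrahydropyranylation) gives a base-stable acetal far more acid-labile than MOM, and the new acetal centre forms without control and is carried as a racemate because it disappears in step 9.

Step 4
Reactants: 5 3',5'-dihydroxyacetophenone
Product: 6 3',5'-bis(methoxymethoxy)acetophenone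
Conditions: MOMCl (2.5 equiv), iPr2NEt, CH2Cl2, 0 °C → rt
Reagents that add atoms: chloromethyl methyl ether (MOMCl), COCCl
Why: Double O-alkylation of the phenols under amine base is a standard acetal protection and leaves the methyl ketone untouched.

Step 5
Reactants: 6 3',5'-bis(methoxymethoxy)acetophenone; 4 2-[4-bromo-2-(methoxymethoxy)phenoxy]oxane
Product: 7 1-[3,5-bis(methoxymethoxy)phenyl]-2-[3-(methoxymethoxy)-4-(oxan-2-yloxy)phenyl]ethan-1-one
Conditions: Pd2(dba)3 (cat.), Xantphos, NaOtBu, THF, 70 °C
Reagents that add atoms: none
Why: Buchwald–Hartwig-type palladium-catalysed α-arylation of the methyl ketone enolate joins C2 to ring B, the wide-bite-angle ligand and the stabilised product enolate hold it at monoarylation, and MOM and THP acetals are inert to NaOtBu.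

Step 6
Reactants: 7 the deoxybenzoin from step 5
Product: 8 (1S)-1-[3,5-bis(methoxymethoxy)phenyl]-2-[3-(methoxymethoxy)-4-(oxan-2-yloxy)phenyl]ethan-1-ol
Conditions: RuCl(p-cymene)[(S,S)-TsDPEN] (cat.), HCO2Na, MeOH–H2O, 40 °C
Reagents that add atoms: none
Why: In this Noyori asymmetric transfer hydrogenation the (S,S)-catalyst recognises the aryl group conjugated to the carbonyl and delivers hydride to the Re face, which sets the future C3 as the (S)-carbinol, and the near-neutral formate medium spares the THP acetal.

Step 7
Reactants: 9 4-fluoro-3-hydroxybenzonitrile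
Product: 10 4-fluoro-3-(oxan-2-yloxy)benzonitrile
Conditions: 3,4-dihydro-2H-pyran, PPTS (cat.), CH2Cl2, rt
Reagents that add atoms: 3,4-dihydro-2H-pyran, C1=COCCC1
Why: Tetrahydropyranylation masks O1 so that ring A stays neutral and electrophilic, and the acetal centre again forms without control and is removed in step 9.

Step 8
Reactants: 8 the (S)-alcohol from step 6; 10 4-fluoro-3-(oxan-2-yloxy)benzonitrile
Product: 11 4-{(1S)-1-[3,5-bis(methoxymethoxy)phenyl]-2-[3-(methoxymethoxy)-4-(oxan-2-yloxy)phenyl]ethoxy}-3-(oxan-2-yloxy)benzonitrile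
Conditions: NaH (1.05 equiv), DMF, 0 °C, then 10, 0 °C → rt, argon
Reagents that add atoms: none
Why: Nucleophilic aromatic substitution (addition–elimination) of the fluoride para to the nitrile forms the aryl–O4 bond without touching the C3–O bond, so the configuration is retained, and a nitrile cannot take hydride from the benzylic alkoxide.

Step 9
Reactants: 11 the nitrile ether from step 8
Product: 14 4-{(1S)-1-[3,5-bis(methoxymethoxy)phenyl]-2-[4-hydroxy-3-(methoxymethoxy)phenyl]ethoxy}-3-hydroxybenzaldehyde, via N-alumanyl aldimine 12 (not isolated), via bis-THP aldehyde 13 (not isolated)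
Conditions: iBu2AlH (1.3 equiv), toluene, −78 °C; then AcOH–THF–H2O (4:2:1), −78 → 45 °C
Reagents that add atoms: water, O
Why: Partial nitrile reduction stops at the N-alumanyl aldimine, aqueous acetic acid hydrolyses it to the aldehyde, and the same medium cleaves both aryl THP acetals (acetal hydrolysis) while the three less labile MOM ethers and C3 stay unchanged.

Step 10
Reactants: 14 the dihydroxy aldehyde from step 9
Product: 16 (2R,3R)-3-[3,5-bis(methoxymethoxy)phenyl]-2-[4-hydroxy-3-(methoxymethoxy)phenyl]-2,3-dihydro-1,4-benzodioxine-7-carbaldehyde, via para-quinone methide 15 (not isolated)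
Conditions: Ag2O (1.5 equiv), 4 Å molecular sieves, dry CH2Cl2 (high dilution), rt, dark
Reagents that add atoms: none
Why: Ag2O removes two electrons and two protons from the electron-rich 4-alkyl-2-alkoxyphenol of ring B (phenoxyl radical, then loss of a C2–H) to give para-quinone methide 15, while the formyl-deactivated O1–H phenol of ring A and the MOM-masked rings are untouched. O1 then adds to C2 in an oxa-1,6-conjugate addition that rearomatises ring B; the closest known reaction types are the oxidative cyclisation of 2-hydroxyaryl-tethered 4-alkylphenols to flavans and the phenol capture of quinone methides in benzodioxane neolignan couplings. The ring closes in the 6-exo-trig mode, since the C2=C1' bond that is consumed lies outside the new six-membered ring. C2 is controlled by the fixed C3 centre: rings B and C both take equatorial positions in the half-chair transition state, which gives the (2R,3R)-trans product, and the free para-hydroxyl lets the addition reverse (as in the C2 epimerisation of flavan-3-ols), so any cis isomer can drain to the trans isomer. The step needs chemoselectivity between two phenols and site selectivity for C2–H; the formyl group on ring A secures the first, C2 being the only benzylic position para to a free hydroxyl secures the second, and C3 cannot ionise because the oxygens of ring C are meta. Dilution, dry solvent and the absence of soluble base disfavour radical coupling at C5 of ring B, capture by water and tautomerisation of 15 by loss of the C3 proton.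

Step 11
Reactants: 16 the trans-benzodioxane phenol from step 10
Product: 17 (2R,3R)-2-[3,4-bis(methoxymethoxy)phenyl]-3-[3,5-bis(methoxymethoxy)phenyl]-2,3-dihydro-1,4-benzodioxine-7-carbaldehyde
Conditions: MOMCl, iPr2NEt, CH2Cl2, 0 °C → rt
Reagents that add atoms: chloromethyl methyl ether (MOMCl), COCCl
Why: O-Alkylation of the single free phenol removes the para-hydroxyl that makes C2–O1 reversible, so the trans-dioxane is locked against the strong base of step 15.

Step 12
Reactants: 18 3,5-dihydroxybenzyl alcohol
Product: 19 [3,5-bis(methoxymethoxy)phenyl]methanol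
Conditions: MOMCl (2.1 equiv), K2CO3, acetone, 0 °C → rt
Reagents that add atoms: chloromethyl methyl ether (MOMCl), COCCl
Why: Carbonate deprotonates only the phenols, so this chemoselective phenoxide O-alkylation, familiar from the benzylation of the same triol, leaves the benzylic alcohol free.

Step 13
Reactants: 19 [3,5-bis(methoxymethoxy)phenyl]methanol
Product: 20 1-(bromomethyl)-3,5-bis(methoxymethoxy)benzene
Conditions: CBr4, PPh3, CH2Cl2, 0 °C
Reagents that add atoms: carbon tetrabromide, BrC(Br)(Br)Br
Why: The Appel bromination converts the primary benzylic alcohol into the bromide under essentially neutral conditions that MOM ethers tolerate.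

Step 14
Reactants: 20 1-(bromomethyl)-3,5-bis(methoxymethoxy)benzene
Product: 21 diethyl [3,5-bis(methoxymethoxy)benzyl]phosphonate
Conditions: P(OEt)3 (neat), 130 °C
Reagents that add atoms: triethyl phosphite, CCOP(OCC)OCC
Why: The Michaelis–Arbuzov reaction of a reactive benzylic bromide is reliable, and the volatile bromoethane distils out and drives it to completion.

Step 15
Reactants: 17 the tetra-MOM aldehyde from step 11; 21 diethyl [3,5-bis(methoxymethoxy)benzyl]phosphonate
Product: 22 cassigarol E hexakis(methoxymethyl) ether, (2R,3R), (E)-alkene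
Conditions: KOtBu, THF, 0 °C, then 17, 0 °C → rt
Reagents that add atoms: none
Why: Horner–Wadsworth–Emmons olefination of a non-enolisable aromatic aldehyde with a benzylic phosphonate anion gives the (E)-stilbene, and 17 has no acidic proton or base-labile group, so C2 and C3 are not disturbed.

Step 16
Reactants: 22 cassigarol E hexakis(methoxymethyl) ether
Product: 23 cassigarol E
Conditions: aq. HCl (cat.), MeOH–THF, 40 °C, argon
Reagents that add atoms: none
Why: Brønsted acid-catalysed transacetalisation to methanol removes all six aryl MOM groups under conditions in which O1 and O4 are hardly protonated, C3–O4 cannot ionise, and any reversible opening at C2–O1 recloses to the trans ring.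

## Compound list

1 | catechol | Oc1ccccc1O | starting material
2 | 2-(methoxymethoxy)phenol | COCOc1ccccc1O | intermediate
3 | 4-bromo-2-(methoxymethoxy)phenol | COCOc1cc(Br)ccc1O | intermediate
4 | 2-[4-bromo-2-(methoxymethoxy)phenoxy]oxane (racemic acetal) | COCOc1cc(Br)ccc1OC1CCCCO1 | intermediate
5 | 3',5'-dihydroxyacetophenone | CC(=O)c1cc(O)cc(O)c1 | starting material
6 | 3',5'-bis(methoxymethoxy)acetophenone | CC(=O)c1cc(OCOC)cc(OCOC)c1 | intermediate
7 | 1-[3,5-bis(methoxymethoxy)phenyl]-2-[3-(methoxymethoxy)-4-(oxan-2-yloxy)phenyl]ethan-1-one | O=C(Cc1ccc(OC2CCCCO2)c(OCOC)c1)c1cc(OCOC)cc(OCOC)c1 | intermediate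
8 | (1S)-1-[3,5-bis(methoxymethoxy)phenyl]-2-[3-(methoxymethoxy)-4-(oxan-2-yloxy)phenyl]ethan-1-ol (acetal epimers) | O[C@@H](Cc1ccc(OC2CCCCO2)c(OCOC)c1)c1cc(OCOC)cc(OCOC)c1 | intermediate
9 | 4-fluoro-3-hydroxybenzonitrile | N#Cc1ccc(F)c(O)c1 | starting material
10 | 4-fluoro-3-(oxan-2-yloxy)benzonitrile (racemic acetal) | N#Cc1ccc(F)c(OC2CCCCO2)c1 | intermediate
11 | 4-{(1S)-1-[3,5-bis(methoxymethoxy)phenyl]-2-[3-(methoxymethoxy)-4-(oxan-2-yloxy)phenyl]ethoxy}-3-(oxan-2-yloxy)benzonitrile (acetal epimers) | N#Cc1ccc(O[C@@H](Cc2ccc(OC3CCCCO3)c(OCOC)c2)c2cc(OCOC)cc(OCOC)c2)c(OC2CCCCO2)c1 | intermediate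
12 | N-(diisobutylalumanyl) aldimine derived from 11, (S) at C3 | CC(C)C[Al](CC(C)C)N=Cc1ccc(O[C@@H](Cc2ccc(OC3CCCCO3)c(OCOC)c2)c2cc(OCOC)cc(OCOC)c2)c(OC2CCCCO2)c1 | intermediate
13 | 4-{(1S)-1-[3,5-bis(methoxymethoxy)phenyl]-2-[3-(methoxymethoxy)-4-(oxan-2-yloxy)phenyl]ethoxy}-3-(oxan-2-yloxy)benzaldehyde | O=Cc1ccc(O[C@@H](Cc2ccc(OC3CCCCO3)c(OCOC)c2)c2cc(OCOC)cc(OCOC)c2)c(OC2CCCCO2)c1 | intermediate
14 | 4-{(1S)-1-[3,5-bis(methoxymethoxy)phenyl]-2-[4-hydroxy-3-(methoxymethoxy)phenyl]ethoxy}-3-hydroxybenzaldehyde (key-step precursor) | O=Cc1ccc(O[C@@H](Cc2ccc(O)c(OCOC)c2)c2cc(OCOC)cc(OCOC)c2)c(O)c1 | intermediate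
15 | 4-{(1S)-1-[3,5-bis(methoxymethoxy)phenyl]-2-[3-(methoxymethoxy)-4-oxocyclohexa-2,5-dien-1-ylidene]ethoxy}-3-hydroxybenzaldehyde (para-quinone methide) | O=Cc1ccc(O[C@@H](C=C2C=CC(=O)C(OCOC)=C2)c2cc(OCOC)cc(OCOC)c2)c(O)c1 | intermediate
16 | (2R,3R)-3-[3,5-bis(methoxymethoxy)phenyl]-2-[4-hydroxy-3-(methoxymethoxy)phenyl]-2,3-dihydro-1,4-benzodioxine-7-carbaldehyde (trans; key-step product) | O=Cc1ccc2c(c1)O[C@H](c1ccc(O)c(OCOC)c1)[C@@H](c1cc(OCOC)cc(OCOC)c1)O2 | intermediate
17 | (2R,3R)-2-[3,4-bis(methoxymethoxy)phenyl]-3-[3,5-bis(methoxymethoxy)phenyl]-2,3-dihydro-1,4-benzodioxine-7-carbaldehyde | O=Cc1ccc2c(c1)O[C@H](c1ccc(OCOC)c(OCOC)c1)[C@@H](c1cc(OCOC)cc(OCOC)c1)O2 | intermediate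
18 | 3,5-dihydroxybenzyl alcohol | OCc1cc(O)cc(O)c1 | starting material
19 | [3,5-bis(methoxymethoxy)phenyl]methanol | OCc1cc(OCOC)cc(OCOC)c1 | intermediate
20 | 1-(bromomethyl)-3,5-bis(methoxymethoxy)benzene | BrCc1cc(OCOC)cc(OCOC)c1 | intermediate
21 | diethyl [3,5-bis(methoxymethoxy)benzyl]phosphonate | CCOP(=O)(Cc1cc(OCOC)cc(OCOC)c1)OCC | intermediate
22 | cassigarol E hexakis(methoxymethyl) ether, (2R,3R), (E) | COCOc1cc(OCOC)cc(/C=C/c2ccc3c(c2)O[C@H](c2ccc(OCOC)c(OCOC)c2)[C@@H](c2cc(OCOC)cc(OCOC)c2)O3)c1 | intermediate
23 | cassigarol E, (2R,3R), (E) | Oc1cc(O)cc(/C=C/c2ccc3c(c2)O[C@H](c2ccc(O)c(O)c2)[C@@H](c2cc(O)cc(O)c2)O3)c1 | target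

Total step count: 16.
Longest linear sequence: 11 steps (1, 2, 3, 5, 6, 8, 9, 10, 11, 15, 16).

## Steps most likely to fail

**Step 10.**
- Phenoxyl radicals of ring B may couple at the free C5 position before the second oxidation.
- The quinone methide may tautomerise by loss of the C3 proton, which would erase C3, or it may be captured by traces of water.
- The product phenol may be oxidised further.
- The kinetic closure may show only a weak trans preference.

The fallback sets out from 14 and returns at 16, and it separates oxidation from ring closure. Compound 14 is treated with DDQ in CH2Cl2–MeOH. This is a known benzylic methoxylation of 4-alkylphenols in which the solvent captures the quinone methide. It gives the C2 methyl ether F1 as both C2 epimers. Catalytic PPTS in dry CH2Cl2 then ionises this para-hydroxybenzylic ether. O1 closes the ring under thermodynamic control with loss of methanol, and both epimers converge on trans-16 while the MOM ethers persist.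

**Step 8.**
- Substitution at the hindered, alkoxy-flanked C–F carbon may be slow.
- The alkoxide may induce elimination of the aryloxide from the product.
- Trace ketone may mediate hydride exchange and lower the enantiopurity.

The fallback sets out from 7 and returns at 14, and it forms the C3–O4 bond instead of the aryl–O4 bond. Ketone 7 is reduced with RuCl(p-cymene)[(R,R)-TsDPEN] and HCO2Na to the (R)-alcohol F2. A Mitsunobu reaction (PPh3, DIAD, toluene, 0 °C) with commercial 3,4-dihydroxybenzaldehyde follows. Its 4-hydroxyl, para to the formyl group, is the more acidic and reacts preferentially. The reaction inverts the carbinol centre and gives the (S)-aryl ether F3 with O1–H already free. AcOH–THF–H2O at 45 °C removes the single THP group and delivers 14.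

**Step 16.**
- Acid may open C2–O1 with capture by solvent.
- Formaldehyde equivalents may attack the liberated resorcinol rings.
- The electron-rich stilbene may oligomerise.
- Cleavage of the six acetals may stay incomplete.

The fallback sets out from 22 and returns at 23, and it replaces acid hydrolysis by a protecting-group exchange. TESOTf and 2,2'-bipyridyl in CH2Cl2 at 0 °C, a known non-acidic conversion of aryl MOM ethers into aryl silyl ethers, give the hexakis(triethylsilyl) ether F4. Buffered fluoride (Et3N·3HF, THF, 0 °C) then desilylates F4 to 23.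

Further compounds
F1 | step 10 | 4-{(1R)-1-[3,5-bis(methoxymethoxy)phenyl]-2-[4-hydroxy-3-(methoxymethoxy)phenyl]-2-methoxyethoxy}-3-hydroxybenzaldehyde (C3 geometry as in 14, both epimers at C2) | O=Cc1ccc(O[C@@H](C(OC)c2ccc(O)c(OCOC)c2)c2cc(OCOC)cc(OCOC)c2)c(O)c1
F2 | step 8 | (1R)-1-[3,5-bis(methoxymethoxy)phenyl]-2-[3-(methoxymethoxy)-4-(oxan-2-yloxy)phenyl]ethan-1-ol | O[C@H](Cc1ccc(OC2CCCCO2)c(OCOC)c1)c1cc(OCOC)cc(OCOC)c1
F3 | step 8 | 4-{(1S)-1-[3,5-bis(methoxymethoxy)phenyl]-2-[3-(methoxymethoxy)-4-(oxan-2-yloxy)phenyl]ethoxy}-3-hydroxybenzaldehyde | O=Cc1ccc(O[C@@H](Cc2ccc(OC3CCCCO3)c(OCOC)c2)c2cc(OCOC)cc(OCOC)c2)c(O)c1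
F4 | step 16 | cassigarol E hexakis(triethylsilyl) ether, (2R,3R), (E) | CC[Si](CC)(CC)Oc1cc(O[Si](CC)(CC)CC)cc(/C=C/c2ccc3c(c2)O[C@H](c2ccc(O[Si](CC)(CC)CC)c(O[Si](CC)(CC)CC)c2)[C@@H](c2cc(O[Si](CC)(CC)CC)cc(O[Si](CC)(CC)CC)c2)O3)c1
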